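**Retrosynthetic overview**

1. The only ring is the benzene ring (C1 CO2H, C2 OH, C3 H, C4 OH, C5 CH3, C6 13-methyltetradecyl). The strategy rests on its C2 carbinol carbon, which lies between C1 and C3 and can be carbon monoxide if C3–C4 is a terminal alkyne, C5 a propargylic carbinol carbon and C6=C1 an enoate alkene.
2. Key disconnection, forming the ring in one step: Rh(I)/CO [5+1] benzannulation of a tertiary 3-pivaloyloxy-1,4-enyne. The pivalate shifts from C5 to C4 and CO is inserted between C3 and C1 (bonds C2–C3 and C1–C2).
3. The enyne comes from addition of ethynylmagnesium bromide to the ketone of benzyl (E)-3-(13-methyltetradecyl)-4-oxopent-2-enoate, followed by O-pivaloylation.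
4. The E-enone ester comes from a Horner–Wadsworth–Emmons reaction of an α-alkyl β-ketophosphonate with benzyl glyoxylate. The phosphonate is built from 12-bromododecan-1-ol and isobutylmagnesium bromide by Cu-catalysed coupling, bromination, Arbuzov reaction and acetylation.
5. A benzyl ester is carried instead of a methyl ester, so that the hindered, decarboxylation-prone 2,6-disubstituted β-resorcylic acid is released last by neutral hydrogenolysis, after hydrolysis of the aryl pivalate.

Key step: step 9

Remark: the target has no stereocentre and no stereogenic double bond, so the structure as drawn is the single species required; the propargylic centre of the enyne is carried racemic and is erased on aromatisation.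

**Route**

Step 1
Reactants: 1 12-bromododecan-1-ol; 2 isobutylmagnesium bromide
Product: 3 14-methylpentadecan-1-ol
Conditions: 2 (3 equiv), Li2CuCl4 (3 mol %), THF, −20 °C → rt; then 1 M HCl, 0 °C
Reagents that add atoms: none
Why: Copper-catalysed Kochi-type sp3–sp3 cross-coupling of a primary alkyl bromide with a primary Grignard reagent should be clean, because the first equivalent of Grignard only converts the hydroxyl into an inert bromomagnesium alkoxide and the catalytic cuprate displaces bromide by SN2 at low temperature.

Step 2
Reactants: 3 14-methylpentadecan-1-ol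
Product: 4 1-bromo-14-methylpentadecane
Conditions: CBr4, PPh3, CH2Cl2, 0 °C → rt
Reagents that add atoms: carbon tetrabromide, BrC(Br)(Br)Br
Why: Appel reaction, in which the alkoxyphosphonium ion is displaced by bromide in an SN2 step at an unhindered primary carbon with no other functional group present.

Step 3
Reactants: 4 1-bromo-14-methylpentadecane
Product: 5 diethyl (14-methylpentadecyl)phosphonate
Conditions: P(OEt)3 (neat, excess), 150 °C, bromoethane distilled off
Reagents that add atoms: triethyl phosphite, CCOP(OCC)OCC
Why: Michaelis–Arbuzov reaction, reliable for unbranched primary bromides because SN2 attack by phosphorus is followed by dealkylation of the phosphonium ion by bromide and the volatile co-product leaves the melt.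

Step 4
Reactants: 5 diethyl (14-methylpentadecyl)phosphonate; 6 N-methoxy-N-methylacetamide
Product: 8 diethyl (16-methyl-2-oxoheptadecan-3-yl)phosphonate (racemic), via lithiated phosphonate 7 (not isolated)
Conditions: n-BuLi, THF, −78 °C; then 6, −78 → 0 °C; then 1 M HCl, 0 °C
Reagents that add atoms: none
Why: α-Lithiation of the alkylphosphonate and acylation with a Weinreb amide should stop at the ketone because the chelated tetrahedral adduct collapses only on work-up, so the acidic β-ketophosphonate cannot quench unreacted carbanion; the new P-bearing stereocentre is formed racemic and disappears in step 6.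

Step 5
Reactants: 9 dibenzyl L-tartrate
Product: 10 benzyl glyoxylate
Conditions: H5IO6, Et2O, rt; filtered, dried (MgSO4, toluene azeotrope), used crude
Reagents that add atoms: none
Why: Malaprade glycol cleavage of the vicinal diol by periodic acid should give two molecules of the glyoxylate, the benzyl esters being untouched under these non-basic conditions.

Step 6
Reactants: 8 diethyl (16-methyl-2-oxoheptadecan-3-yl)phosphonate; 10 benzyl glyoxylate
Product: 11 benzyl (2E)-3-(13-methyltetradecyl)-4-oxopent-2-enoate
Conditions: LiCl, DBU, MeCN/THF, 0 °C → rt
Reagents that add atoms: none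
Why: Horner–Wadsworth–Emmons olefination under Masamune–Roush conditions with the highly electrophilic glyoxylate aldehyde should give the trisubstituted alkene under thermodynamic control as the 2E isomer (ester trans to acetyl, the fumarate-like arrangement), the position of the chain being fixed by the phosphonate carbon.

Step 7
Reactants: 11 benzyl (2E)-3-(13-methyltetradecyl)-4-oxopent-2-enoate; 12 ethynylmagnesium bromide
Product: 13 benzyl (2E)-4-hydroxy-4-methyl-3-(13-methyltetradecyl)hex-2-en-5-ynoate (racemic)
Conditions: 12 (1.3 equiv, 0.5 M in THF), THF, −78 → −30 °C; then 1 M HCl, 0 °C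
Reagents that add atoms: none
Why: 1,2-Addition of an alkynyl Grignard reagent should occur at the methyl ketone, which is more electrophilic than the conjugated benzyl ester, and sp-carbon nucleophiles do not add in a conjugate sense without copper; the new carbinol stereocentre is formed racemic, which is without consequence because it becomes an aromatic carbon in step 9, and the E geometry rules out lactonisation.

Step 8
Reactants: 13 benzyl (2E)-4-hydroxy-4-methyl-3-(13-methyltetradecyl)hex-2-en-5-ynoate
Product: 15 benzyl (2E)-4-methyl-3-(13-methyltetradecyl)-4-(pivaloyloxy)hex-2-en-5-ynoate (racemic), via lithium alkoxide 14 (not isolated)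
Conditions: LiHMDS (1.05 equiv), THF, −78 °C; then PivCl, −78 → 0 °C
Reagents that add atoms: pivaloyl chloride, CC(C)(C)C(=O)Cl
Why: O-Acylation of the preformed lithium alkoxide with the acid chloride (esterification) overcomes the low reactivity of the hindered tertiary alcohol, one equivalent of amide base removing the O–H proton in preference to the alkyne C–H or the γ-C–H of the enoate.

Step 9
Reactants: 15 benzyl (2E)-4-methyl-3-(13-methyltetradecyl)-4-(pivaloyloxy)hex-2-en-5-ynoate; 16 carbon monoxide
Product: 18 benzyl 2-hydroxy-5-methyl-6-(13-methyltetradecyl)-4-(pivaloyloxy)benzoate, via dienylketene 17 (not isolated)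
Conditions: [Rh(CO)2Cl]2 (5 mol %), CO (1 atm), ClCH2CH2Cl, 70 °C
Reagents that add atoms: none
Why: Rh(I) binds the terminal alkyne, the pivalate carbonyl oxygen adds 5-exo to the internal alkyne carbon and the propargylic C–O bond breaks, so that the ester ends up on the future C4 and a rhodium vinylcarbene sits on the future C3, where CO inserts (bond C2–C3) to give dienylketene 17 or its acyl-rhodacycle equivalent. The closest known reaction type is the Rh-catalysed carbonylative [5+1] benzannulation of 3-acyloxy-1,4-enynes to resorcinol monoesters, applied here to a tertiary ester with an acceptor-substituted alkene. The benzene ring closes by disrotatory 6π-electrocyclisation of the ketene-diene (or by C–C reductive elimination from the acyl rhodacycle), which joins the CO carbon to the enoate α-carbon (bond C1–C2), and the resulting cyclohexa-2,4-dienone, whose ring proton lies between ketone and ester, should enolise irreversibly to the hydrogen-bonded salicylate. No stereocentre is created, and the racemic propargylic centre of 15 becomes the aromatic C5. The step needs 1,2- rather than 1,3-acyloxy migration, which the unsubstituted alkyne terminus secures because attack at the internal carbon places the carbene on the CH end, helped by the acceptor-substituted alkene, which disfavours ionisation of the tertiary ester. It also needs the alkenyl arm cis to the carbene on the new C4=C5 bond, which chelation of rhodium by the alkyne and alkene of the 1,4-enyne should provide, and the 2E geometry of 15 turns H rather than CO2Bn to the inside of the closing triene.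

Step 10
Reactants: 18 benzyl 2-hydroxy-5-methyl-6-(13-methyltetradecyl)-4-(pivaloyloxy)benzoate
Product: 19 benzyl 2,4-dihydroxy-5-methyl-6-(13-methyltetradecyl)benzoate
Conditions: LiOH·H2O, THF/H2O (3:1), N2, rt; then 1 M HCl, 0 °C
Reagents that add atoms: none
Why: Saponification of the aryl pivalate, an activated phenyl ester whose phenoxide leaving group is para to the benzoate carbonyl, should be selective because the benzyl ester is a 2,6-disubstituted, phenoxide-deactivated salicylate that resists hydroxide at room temperature and cannot be transesterified in an alcohol-free medium.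

Step 11
Reactants: 19 benzyl 2,4-dihydroxy-5-methyl-6-(13-methyltetradecyl)benzoate
Product: 20 2,4-dihydroxy-5-methyl-6-(13-methyltetradecyl)benzoic acid (target CNP0092306.0)
Conditions: H2 (1 atm), 10% Pd/C, EtOAc, rt; concentrated below 30 °C
Reagents that add atoms: none
Why: Catalytic hydrogenolysis of the benzyl ester (O-debenzylation) frees the acid under neutral conditions at room temperature, which avoids the forcing hydrolysis a hindered alkyl ester would need and the decarboxylation to which 2,4-dihydroxybenzoic acids are prone, and nothing else in the molecule is reducible.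

**Compound list**

1 | 12-bromododecan-1-ol | OCCCCCCCCCCCCBr | starting material
2 | isobutylmagnesium bromide | CC(C)C[Mg]Br | starting material
3 | 14-methylpentadecan-1-ol | OCCCCCCCCCCCCCC(C)C | intermediate
4 | 1-bromo-14-methylpentadecane | BrCCCCCCCCCCCCCC(C)C | intermediate
5 | diethyl (14-methylpentadecyl)phosphonate | CCOP(=O)(OCC)CCCCCCCCCCCCCC(C)C | intermediate
6 | N-methoxy-N-methylacetamide | CC(=O)N(C)OC | starting material
7 | diethyl (1-lithio-14-methylpentadecyl)phosphonate | [Li]C(CCCCCCCCCCCCC(C)C)P(=O)(OCC)OCC | intermediate
8 | diethyl (16-methyl-2-oxoheptadecan-3-yl)phosphonate (racemic) | CC(=O)C(CCCCCCCCCCCCC(C)C)P(=O)(OCC)OCC | intermediate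
9 | dibenzyl L-tartrate, dibenzyl (2R,3R)-2,3-dihydroxybutanedioate | O=C(OCc1ccccc1)[C@H](O)[C@@H](O)C(=O)OCc1ccccc1 | starting material
10 | benzyl glyoxylate (benzyl 2-oxoacetate) | O=CC(=O)OCc1ccccc1 | intermediate
11 | benzyl (2E)-3-(13-methyltetradecyl)-4-oxopent-2-enoate | CC(=O)/C(CCCCCCCCCCCCC(C)C)=C/C(=O)OCc1ccccc1 | intermediate
12 | ethynylmagnesium bromide | C#C[Mg]Br | starting material
13 | benzyl (2E)-4-hydroxy-4-methyl-3-(13-methyltetradecyl)hex-2-en-5-ynoate (racemic) | C#CC(C)(O)/C(CCCCCCCCCCCCC(C)C)=C/C(=O)OCc1ccccc1 | intermediate
14 | lithium alkoxide of 13 (racemic) | [Li+].C#CC(C)([O-])/C(CCCCCCCCCCCCC(C)C)=C/C(=O)OCc1ccccc1 | intermediate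
15 | benzyl (2E)-4-methyl-3-(13-methyltetradecyl)-4-(pivaloyloxy)hex-2-en-5-ynoate (racemic) | C#CC(C)(OC(=O)C(C)(C)C)/C(CCCCCCCCCCCCC(C)C)=C/C(=O)OCc1ccccc1 | intermediate
16 | carbon monoxide | [C-]#[O+] | starting material
17 | benzyl (2E,4E)-4-methyl-3-(13-methyltetradecyl)-7-oxo-5-(pivaloyloxy)hepta-2,4,6-trienoate (dienylketene, free or Rh-bound) | O=C=C/C(OC(=O)C(C)(C)C)=C(C)\C(CCCCCCCCCCCCC(C)C)=C\C(=O)OCc1ccccc1 | intermediate
18 | benzyl 2-hydroxy-5-methyl-6-(13-methyltetradecyl)-4-(pivaloyloxy)benzoate | O=C(OCc1ccccc1)c1c(O)cc(OC(=O)C(C)(C)C)c(C)c1CCCCCCCCCCCCC(C)C | intermediate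
19 | benzyl 2,4-dihydroxy-5-methyl-6-(13-methyltetradecyl)benzoate | O=C(OCc1ccccc1)c1c(O)cc(O)c(C)c1CCCCCCCCCCCCC(C)C | intermediate
20 | 2,4-dihydroxy-5-methyl-6-(13-methyltetradecyl)benzoic acid | Cc1c(O)cc(O)c(C(=O)O)c1CCCCCCCCCCCCC(C)C | target

**Step count and risks**

Total step count: 11. Longest linear sequence: 10 (steps 1–4 and 6–11; step 5 is a one-step side branch).

Steps most likely to fail:

Step 9. The pivalate may shift 1,3 to give an allenyl ester instead of 1,2. The vinylcarbene may close to a five-membered ring without taking up CO. The trisubstituted, electron-poor alkene may fail to engage, so that the catalyst stalls. The fallback builds the ring by classical Michael–Claisen annulation and aromatisation. It sets out from alcohol 3, which is oxidised (TEMPO, PhI(OAc)2, CH2Cl2) to 14-methylpentadecanal F1. Wittig olefination with commercial 3-(triphenylphosphoranylidene)butan-2-one (toluene, reflux) should give (3E)-3,17-dimethyloctadec-3-en-2-one F2. Conjugate addition of dibenzyl malonate (NaH, THF, reflux) should give dibenzyl 2-(3,17-dimethyl-2-oxooctadecan-4-yl)propanedioate F3. F3 should close in the same flask, by Claisen condensation of the methyl ketone enolate onto one benzyl ester, to benzyl 2-hydroxy-5-methyl-6-(13-methyltetradecyl)-4-oxocyclohex-2-ene-1-carboxylate F4. Dehydrogenation with Br2 in DMF (0 → 80 °C) should aromatise F4 to compound 19, where the route is rejoined before step 11.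

Step 6. Geometric control may be lost, and any Z enoate would be removed as a butenolide in step 7. The α-branched phosphonate anion may also react slowly while the glyoxylate oligomerises under base. The fallback is a Wittig reaction of the corresponding stabilised triphenylphosphorane, which is more reliably E-selective. It sets out from bromide 4, which with PPh3 (MeCN, reflux) should give (14-methylpentadecyl)triphenylphosphonium bromide F5. NaHMDS (THF, −78 °C) converts F5 into (14-methylpentadecylidene)triphenyl-λ5-phosphane F6. Acetyl chloride (0.5 equiv) acylates F6 with transylidation to 16-methyl-3-(triphenyl-λ5-phosphanylidene)heptadecan-2-one F7, and the other half of F6 returns as recyclable phosphonium salt. Heating F7 with benzyl glyoxylate 10 (toluene, 80 °C) should give compound 11, where the route is rejoined before step 7.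

Step 7. Attack may compete at the doubly activated alkene or at the ester, the methyl ketone may be enolised, and double addition may occur through the bis-magnesium acetylide that forms by disproportionation of the reagent. Acylation of the hindered alcohol in step 8 may also be sluggish. The fallback uses a silyl-capped lithium acetylide with acylation in the same flask, and so replaces steps 7 and 8. It sets out from enone ester 11. Commercial lithium (trimethylsilyl)acetylide (THF, −78 °C) should give the lithium alkoxide of benzyl (2E)-4-hydroxy-4-methyl-3-(13-methyltetradecyl)-6-(trimethylsilyl)hex-2-en-5-ynoate F8. Trapping with pivaloyl chloride should give benzyl (2E)-4-methyl-3-(13-methyltetradecyl)-4-(pivaloyloxy)-6-(trimethylsilyl)hex-2-en-5-ynoate F9. Desilylation with TBAF/AcOH (THF, 0 °C) should then give compound 15, where the route is rejoined before step 9.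

**Further compounds**

F1 | step 9 | 14-methylpentadecanal | O=CCCCCCCCCCCCCC(C)C
F2 | step 9 | (3E)-3,17-dimethyloctadec-3-en-2-one | CC(=O)/C(C)=C/CCCCCCCCCCCCC(C)C
F3 | step 9 | dibenzyl 2-(3,17-dimethyl-2-oxooctadecan-4-yl)propanedioate (mixture of diastereomers) | CC(=O)C(C)C(CCCCCCCCCCCCC(C)C)C(C(=O)OCc1ccccc1)C(=O)OCc1ccccc1
F4 | step 9 | benzyl 2-hydroxy-5-methyl-6-(13-methyltetradecyl)-4-oxocyclohex-2-ene-1-carboxylate (mixture of stereoisomers) | O=C(OCc1ccccc1)C1C(O)=CC(=O)C(C)C1CCCCCCCCCCCCC(C)C
F5 | step 6 | (14-methylpentadecyl)triphenylphosphonium bromide | CC(C)CCCCCCCCCCCCC[P+](c1ccccc1)(c1ccccc1)c1ccccc1.[Br-]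
F6 | step 6 | (14-methylpentadecylidene)triphenyl-λ5-phosphane | CC(C)CCCCCCCCCCCCC=P(c1ccccc1)(c1ccccc1)c1ccccc1
F7 | step 6 | 16-methyl-3-(triphenyl-λ5-phosphanylidene)heptadecan-2-one | CC(=O)C(CCCCCCCCCCCCC(C)C)=P(c1ccccc1)(c1ccccc1)c1ccccc1
F8 | step 7 | lithium alkoxide of benzyl (2E)-4-hydroxy-4-methyl-3-(13-methyltetradecyl)-6-(trimethylsilyl)hex-2-en-5-ynoate (racemic) | [Li+].C[Si](C)(C)C#CC(C)([O-])/C(CCCCCCCCCCCCC(C)C)=C/C(=O)OCc1ccccc1
F9 | step 7 | benzyl (2E)-4-methyl-3-(13-methyltetradecyl)-4-(pivaloyloxy)-6-(trimethylsilyl)hex-2-en-5-ynoate (racemic) | C[Si](C)(C)C#CC(C)(OC(=O)C(C)(C)C)/C(CCCCCCCCCCCCC(C)C)=C/C(=O)OCc1ccccc1
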